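## Analysis of the target

Atom numbering used throughout: ten-membered ring C1–C10; ring A = C1, C10, C11, C12, C13, C14; γ-lactone = C7–O–C19(=O)–C17–C8; methyl groups C15 (on C1), C16 (on C5), C18 (on C17), C20 (on C11).

The target is a trans-fused bicyclo[8.4.0]tetradecane: cyclohexane ring A is fused through C1–C10 to a ten-membered carbocycle that holds a Z-trisubstituted C5=C6 alkene and carries a γ-lactone annulated across C7–C8. It has eleven stereocentres (C1, C2, C4, C7, C8, C9, C10, C11, C12, C14, C17); C1 is an all-carbon quaternary centre and C8 a fully substituted carbinol. The relationships that matter are: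

- the trans ring fusion (C15 on one face, H10 on the other);
- C20 and the 12-OH on the C15 face of ring A, the 14-OAc on the opposite face;
- 1,3-anti oxygen pairs at C2/C4 and at C12/C14;
- an anti,anti C7–C8–C9 triol in which the C7 and C9 arms are mirror-related about C8;
- O8, C18 and C6 all cis on the lactone ring.

Four secondary acetates sit beside two free hydroxyls (tertiary 8-OH, secondary 12-OH), so the acetate/hydroxyl pattern must come out of the chemistry and cannot be left to a final selective acylation. The 8-hydroxy lactone is a retro-aldol candidate, C4–O and C7–O are both allylic, and the C11 methyl is cis to C15, which is the less stable arrangement whenever C12 is a ketone. The main difficulty is the ten-membered ring, closed against a quaternary ring-fusion carbon that is flanked by oxygenated C2 and C14.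

The strategy rests on ring A: the C12 oxygen is 1,4 to C1, and C1 bears C2 at the carbonyl or carbinol level. That is the pattern left by a 2-silyloxybutadiene (C10=C11–C12(OSi)=C13) adding to an α-methyl enone (C14=C1–C2=O). C2 to C9 then form a tether, so a single cycloaddition can close ring A and the ten-membered ring together.

## Retrosynthetic reasoning

**C14 acetate and C12 hydroxyl (40 ⇒ 39 ⇒ 37).** No skeletal bond is cut. The 14-OAc/12-OH pair is traced to β-hydroxy ketone 39, because an Evans–Tishchenko reduction turns exactly this unit into a 1,3-anti diol monoacetate with the ester on the directing oxygen. This leaves 12-OH free beside four acetates without any protecting group. The C14–O bond is then cut back to the C13=C14 enone 37, which accepts an oxygen equivalent at C14 from the face away from C15.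

**Ring A and C2 adjustments (37 ⇒ 35 ⇒ 33 ⇒ 32 ⇒ 31).** The enone comes from a C12 ketone by dehydrogenation. The C2 carbinol with its C4 acetate comes from the β-hydroxy ketone 32 by a second Evans–Tishchenko reduction (C2/C4 are 1,3-anti). The C11–H bond comes from protonation of the C11=C12 silyl enol ether of 31. What is gained is 31, in which C12 is masked as an enol ether and C2 is a ketone, which is what a cycloaddition delivers. The forward steps must reduce C2 while C12 cannot compete, and must protonate C11 from the face opposite C9 and C15.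

**Key disconnection (31 ⇒ 30).** C1–C10 and C13–C14 are cut together. Cutting here removes both carbocycles and the quaternary centre in one operation and leaves an open chain whose oxygenation is already final at C4, C7, C8, C9 and C19. Any single-bond macrocyclisation would still have to build ring A separately and close the ring against C1. The forward reaction has to give the fused regiochemistry, the trans fusion and the correct diene face.

**C3–C4 (30 ⇒ 29 ⇒ 28 ⇒ 25 + 26).** The silyl ethers are removed and the C3–C4 bond is cut as an aldol between the Z-enal 25 and the methyl ketone 26. A boron enolate is chosen because it attacks only the aldehyde of 25, leaving its methyl ketone and lactone alone. The forward reaction must set C4 by reagent control.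

**C10=C11 and C5=C6 (25 ⇒ 24 ⇒ 22 + 23; 22 ⇒ 21 ⇒ 19 + 20).** The E-enone is cut at C10=C11 to aldehyde 22 and ylide 23; the Z-alkene is cut at C5=C6 to aldehyde 19 and phosphonate 20. Both alkenes are trisubstituted with defined geometry, and carbonyl olefinations of opposite selectivity set them without ambiguity. The ester of 21 must be reduced before any ketone exists, which fixes the order: olefination at C6, one global reduction, olefination at C10.

**Lactone transposition (19 ⇒ 17 ⇒ 15 ⇒ 13).** The C19–O7 lactone is traced to the 1,4-diol 15 by oxidative lactonisation, and 15 to the isomeric C10–O7 lactone 13 by aminolysis. The C10 lactone of 13 is provisional: it protects O7, it is the ring on which C8 and C9 are set, and its carbonyl becomes the C10 aldehyde via the Weinreb amide.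

**C8–O and C9–O (13 ⇒ 12 ⇒ 11).** Both C–O bonds are cut to butenolide 11. A cis-dihydroxylation anti to the C7 substituent of a 5-substituted butenolide gives O8 and O9 cis to each other and trans to C6, which is the anti,anti triol of the target.

**Butenolide and C8–C17 (11 ⇒ 9 ⇒ 7 ⇒ 4 ⇒ 1 + 2).** C9 and C10 are removed as a two-carbon ketene equivalent acting on the α-hydroxy ketone 9. The C8–C17 bond is cut as an auxiliary-controlled aldol between imide 1 and aldehyde 2, which supplies C7 from the chiral pool and C17 from the auxiliary. C19 is reduced at once, so that C17 never sits between two carbonyl groups while C8 is a ketone or an sp2 carbon.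

## Alternatives that were turned down

Alternative 1: The C1–C2 bond is cut and the ten-membered carbocycle is traced to a thirteen-membered cyclic ether. In the forward step n-BuLi removes a propargylic proton at C2 and the carbanion attacks C1 of a C1=C14 alkene while C13–O breaks (a [2,3]-Wittig ring contraction), giving the furan-fused cycloalkynol A1.
- For: the contraction makes the quaternary C1 and the C2 carbinol in one ordered five-membered transition state, starts from an easier large ring, and leaves the C13=C14 alkene where C14 must be oxygenated. On C2 it is stronger than the chosen route, which has to reduce a C2 ketone afterwards.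
- Against: ring A and a macrocyclic ether must both exist first, so the key step makes one C–C bond where the cycloaddition makes two. The lactone travels as a silylfuran, which erases C7, C8 and C17; these must be regenerated by oxidative dearomatisation on the medium ring. The C3≡C4 alkyne must become C3H2–C4H(OAc) with no obvious control element, and deprotonation at the allylic C13 and a [1,2]-shift compete.
- In exchange, the chosen strategy offers a precursor in which C4, C7, C8, C9, C17 and the Z-alkene are already final.

Alternative 2: The C8–C17 bond is cut. In the forward step SmI2 reduces the C–Br bond of an O7 2-bromopropanoate and the samarium enolate adds to a C8 ketone (a tethered Reformatsky reaction), giving A2, the 12-O-silyl ether of the target.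
- For: the annulation is very late and convergent, a chelated cyclic transition state can set C8 and C17 together, and A2 is one desilylation from the target. In end-game brevity it is clearly stronger than the chosen route, which needs seven steps after its key step.
- Against: the step presupposes the whole oxygenated trans-fused six/ten ring system with the Z-alkene and quaternary C1, so it is an end game and not a route to the skeleton. The C8 ketone is flanked by the C9 acetate and the C7 acyloxy group, both α-acyloxy ketone units that SmI2 cleaves reductively in competition with the C–Br bond. Facial selectivity at a ketone in a flexible ten-membered ring is a matter of conformation.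
- In exchange, the chosen strategy sets C8 and C9 on a rigid five-membered ring and C17 by an auxiliary before any carbocycle exists, and spends its one risky step on the skeleton.

Alternative 3: The ten-membered ring is traced to a decalin; C4–C5 is formed and C2–C7 broken. KH with 18-crown-6 sends a C2 alkoxide bearing a vinyl group and a neighbouring (Z)-propenyl group through a chair [3,3] shift (anionic oxy-Cope), and the enolate is trapped with Me3SiCl to give the silyl enol ether A3.
- For: the expansion is a dependable entry to cyclodecenones from six-membered rings, needs no medium-ring cyclisation, transfers chirality through the chair, and leaves C2 as an enol ether. As a ring-forming event it is at least as predictable as a macrocyclising cycloaddition, probably more so.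
- Against: A3 has the wrong pattern for this target. It has an E C6=C7 alkene, an sp3 C5 bearing the methyl, no oxygen at C4 or C7, and C19 still at the alcohol level. The alkene would have to be moved to C5=C6 with Z geometry while oxygen is introduced at C4 and C7 and the lactone is built, all on the medium ring.
- In exchange, the chosen strategy brings these features into the cyclisation precursor finished.

Key step: step 22

Remark on the chemistry: the hemiacetal carbon C19 of 16, 22 and 24 forms as a mixture of epimers and is written without configuration; it becomes the lactone carbonyl again in steps 12 and 18.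

## Route

Step 1
Reactants: 1 (R)-4-benzyl-3-propanoyl-1,3-oxazolidin-2-one; 2 (S)-2,2-dimethyl-1,3-dioxolane-4-carbaldehyde
Product: 4 (R)-4-benzyl-3-[(2R,3R)-3-[(S)-2,2-dimethyl-1,3-dioxolan-4-yl]-3-hydroxy-2-methylpropanoyl]-1,3-oxazolidin-2-one, via dibutylboron Z-enolate 3 (not isolated)
Conditions: Bu2BOTf, i-Pr2NEt, CH2Cl2, −78 → 0 °C; then 2, −78 → 0 °C; pH 7 buffer, MeOH
Reagents that add atoms: none
Why: Evans syn-aldol reaction; the Z-boron enolate reacts through a closed chair transition state on the face away from the benzyl group, so the auxiliary sets C17, while the C8 carbinol formed here is removed in step 4.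

Step 2
Reactants: 4 aldol adduct
Product: 5 (1R,2S)-1-[(S)-2,2-dimethyl-1,3-dioxolan-4-yl]-2-methylpropane-1,3-diol
Conditions: LiBH4, MeOH, THF, 0 °C
Reagents that add atoms: none
Why: Reductive cleavage of the N-acyl oxazolidinone gives the 1,3-diol and releases the auxiliary; C19 is taken to the alcohol level now so that C17 never lies between two carbonyl groups.

Step 3
Reactants: 5 diol
Product: 6 (1R,2S)-3-[tert-butyl(diphenyl)silyl]oxy-1-[(S)-2,2-dimethyl-1,3-dioxolan-4-yl]-2-methylpropan-1-ol
Conditions: t-BuPh2SiCl, imidazole, CH2Cl2, 0 °C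
Reagents that add atoms: tert-butyl(chloro)diphenylsilane, CC(C)(C)[Si](Cl)(c1ccccc1)c1ccccc1
Why: Selective silylation of the primary hydroxyl; the bulky silyl ether survives the acid of step 5 and is the first group to be removed later.

Step 4
Reactants: 6 silyl ether alcohol
Product: 7 (S)-3-[tert-butyl(diphenyl)silyl]oxy-1-[(S)-2,2-dimethyl-1,3-dioxolan-4-yl]-2-methylpropan-1-one
Conditions: Dess–Martin periodinane, NaHCO3, CH2Cl2, 0 °C → rt
Reagents that add atoms: none
Why: Dess–Martin oxidation gives the C8 ketone needed for the butenolide; the buffered, non-basic conditions should leave the two α-stereocentres C17 and C7 untouched.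

Step 5
Reactants: 7 ketone acetonide
Product: 8 (2S,4S)-5-[tert-butyl(diphenyl)silyl]oxy-1,2-dihydroxy-4-methylpentan-3-one
Conditions: AcOH/H2O (4:1), 40 °C
Reagents that add atoms: none
Why: Acid hydrolysis of the terminal acetonide frees O7–H and O6–H; the silyl ether is stable to aqueous acetic acid.

Step 6
Reactants: 8 dihydroxy ketone
Product: 9 (2S,4S)-5-[tert-butyl(diphenyl)silyl]oxy-2-hydroxy-4-methyl-1-(trityloxy)pentan-3-one
Conditions: Ph3CCl, pyridine, DMAP (cat.), CH2Cl2, 0 °C → rt
Reagents that add atoms: trityl chloride, ClC(c1ccccc1)(c1ccccc1)c1ccccc1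
Why: Tritylation is selective for the primary hydroxyl and leaves the secondary α-ketol hydroxyl O7–H free; the trityl group is orthogonal to the silyl ether and adds bulk at C6 for step 8.

Step 7
Reactants: 9 α-hydroxy ketone
Product: 11 (5R)-4-[(2R)-1-[tert-butyl(diphenyl)silyl]oxypropan-2-yl]-5-(trityloxymethyl)furan-2(5H)-one, via O7 phosphoranylideneacetate 10 (not isolated)
Conditions: Ph3P=C=C=O, toluene, 100 °C
Reagents that add atoms: ketenylidenetriphenylphosphorane (Bestmann ylide), O=C=C=P(c1ccccc1)(c1ccccc1)c1ccccc1
Why: The Bestmann ylide acylates O7–H and the resulting ester ylide closes on the C8 ketone in an intramolecular Wittig reaction, the standard butenolide synthesis from α-hydroxy ketones; the neutral conditions spare C7 and C17.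

Step 8
Reactants: 11 butenolide
Product: 12 (3S,4R,5S)-4-[(2S)-1-[tert-butyl(diphenyl)silyl]oxypropan-2-yl]-3,4-dihydroxy-5-(trityloxymethyl)oxolan-2-one
Conditions: OsO4 (10 mol%), NMO, acetone/H2O, rt → 40 °C
Reagents that add atoms: N-methylmorpholine N-oxide, C[N+]1([O-])CCOCC1; water, O
Why: Catalytic syn-dihydroxylation; OsO4 adds to the butenolide face opposite the C7 substituent, the established bias of 5-substituted butenolides, so O8 and O9 enter cis to each other and trans to C6, which is the C7–C8–C9 triol of the target.

Step 9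
Reactants: 12 diol lactone
Product: 13 3,4-O-isopropylidene acetal of 12 (cis-fused dioxolane on O8 and O9)
Conditions: Me2C(OMe)2, PPTS (cat.), acetone, rt
Reagents that add atoms: 2,2-dimethoxypropane, COC(C)(C)OC
Why: Acetonide formation on the cis-diol protects O8 and O9 and later restricts rotation about C8–C9 in the cyclisation precursor.

Step 10
Reactants: 13 acetonide lactone
Product: 14 primary alcohol (C19–OH) of 13, trityl ether and acetonide retained
Conditions: Bu4NF, AcOH, THF, 0 °C → rt
Reagents that add atoms: none
Why: Fluoride cleaves the silyl ether; the acetic acid buffer protects the lactone, and trityl ether and acetonide do not react.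

Step 11
Reactants: 14 hydroxy lactone
Product: 15 (4S,5S)-5-[(1S)-1-hydroxy-2-(trityloxy)ethyl]-5-[(2S)-1-hydroxypropan-2-yl]-N-methoxy-N,2,2-trimethyl-1,3-dioxolane-4-carboxamide
Conditions: MeNHOMe·HCl, i-PrMgCl, THF, −20 → 0 °C
Reagents that add atoms: N,O-dimethylhydroxylamine hydrochloride, CNOC.Cl
Why: Weinreb amide formation by aminolysis of the lactone with the magnesium amide; this frees O7–H and stores C10 as the amide that step 16 turns into the aldehyde; used without delay so that the γ-hydroxy amide does not close back.

Step 12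
Reactants: 15 amide diol
Product: 17 spiro C19 lactone: N-methoxy-N-methylamide at C10 with O8/O9 acetonide and C6 trityl ether (configuration at C7 C8 C9 C17 as in 40), via C19 lactol 16 (not isolated)
Conditions: TEMPO (cat.), PhI(OAc)2, CH2Cl2, rt
Reagents that add atoms: none
Why: TEMPO/PhI(OAc)2 oxidative lactonisation of a 1,4-diol; only the primary hydroxyl is oxidised, the aldehyde is trapped by O7–H as the γ-lactol and oxidised on, which moves O7 from the C10 acyl group to the final C19 lactone.

Step 13
Reactants: 17 trityl ether
Product: 18 C6 primary alcohol of 17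
Conditions: camphorsulfonic acid (cat.), MeOH/CH2Cl2 (1:4), 0 °C
Reagents that add atoms: none
Why: Acid-catalysed methanolysis of the trityl ether; the hindered acetonide, flanked by the amide and lactone carbons, should survive these mild conditions.

Step 14
Reactants: 18 alcohol
Product: 19 C6 aldehyde (6-formyl spiro lactone acetonide Weinreb amide)
Conditions: Dess–Martin periodinane, NaHCO3, CH2Cl2, 0 °C
Reagents that add atoms: none
Why: Dess–Martin oxidation gives the α-acyloxy aldehyde without base, so C7 should not epimerise and O8 should not be eliminated; the aldehyde is used crude.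

Step 15
Reactants: 19 aldehyde; 20 ethyl 2-[bis(2,2,2-trifluoroethoxy)phosphoryl]propanoate
Product: 21 ethyl (Z)-2-methyl-3-(spiro lactone acetonide)prop-2-enoate, the Z C5=C6 enoate with the C10 Weinreb amide
Conditions: KN(SiMe3)2, 18-crown-6, THF, −78 °C
Reagents that add atoms: none
Why: Still–Gennari olefination; the electron-poor phosphonate with a dissociated potassium counter-ion eliminates under kinetic control to the Z-trisubstituted enoate, and lactone and amide are not attacked at −78 °C.

Step 16
Reactants: 21 Z-enoate
Product: 22 C10 aldehyde with C19 lactol and (Z)-allylic alcohol at C4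
Conditions: i-Bu2AlH (5 equiv), CH2Cl2, −78 °C; KNaC4H4O6 (aq)
Reagents that add atoms: none
Why: A single hydride reduction at low temperature takes the enoate to the allylic alcohol, the lactone to the lactol (O7 stays bound) and the Weinreb amide to the aldehyde through its stable chelated aluminium intermediate; it is placed before any ketone exists.

Step 17
Reactants: 22 aldehyde lactol; 23 3-(triphenylphosphoranylidene)butan-2-one
Product: 24 (E)-enone at C10=C11 with C19 lactol and C4 allylic alcohol
Conditions: toluene, 60 °C
Reagents that add atoms: none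
Why: Wittig reaction of a stabilised ylide gives the E-trisubstituted enone; the free α-alkoxy aldehyde should react well before the lactol, which opens to its aldehyde only to a small extent.

Step 18
Reactants: 24 enone lactol
Product: 25 (Z)-enal at C4 with C19 lactone and C10=C11 enone
Conditions: TEMPO (cat.), PhI(OAc)2, CH2Cl2, rt
Reagents that add atoms: none
Why: The same TEMPO/PhI(OAc)2 oxidation returns the lactol to the lactone and takes the allylic alcohol to the Z-enal; O7 is never free beside the Z-enal, which would otherwise close to a dihydrofuranol.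

Step 19
Reactants: 25 enal; 26 3-methylbut-3-en-2-one
Product: 28 (4R)-aldol: C4–OH and C2 isopropenyl ketone and C10=C11 enone on the spiro lactone acetonide, via diisopinocampheylboron enolate 27 (not isolated)
Conditions: 26, (−)-Ipc2BCl, Et3N, Et2O, −78 → 0 °C; then 25, −78 → −20 °C; H2O2, pH 7 buffer, MeOH
Reagents that add atoms: none
Why: Boron-mediated aldol reaction of a methyl ketone; the enol borinate adds only to the aldehyde of 25, and the Ipc ligands derived from (+)-α-pinene are expected, by the reversed facial preference of methyl ketone enolates, to attack the Re face and give 4R (the antipodal borane is used should the sense prove opposite).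

Step 20
Reactants: 28 aldol
Product: 29 C4 tert-butyldimethylsilyl ether of 28
Conditions: t-BuMe2SiOTf, 2,6-lutidine, CH2Cl2, −78 °C
Reagents that add atoms: tert-butyldimethylsilyl triflate, CC(C)(C)[Si](C)(C)OS(=O)(=O)C(F)(F)F
Why: Silylation of the β-hydroxy ketone prevents retro-aldol and dehydration in the thermal step; 2,6-lutidine at −78 °C does not enolise the ketones.

Step 21
Reactants: 29 bis-enone
Product: 30 cyclisation precursor: 2-silyloxydiene C13=C12(OSi)–C11=C10 and isopropenyl ketone C14=C1–C2=O
Conditions: t-BuMe2SiOTf (1.1 equiv), Et3N, CH2Cl2, −78 → −40 °C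
Reagents that add atoms: tert-butyldimethylsilyl triflate, CC(C)(C)[Si](C)(C)OS(=O)(=O)C(F)(F)F
Why: Soft enolisation (silyl triflate with amine) of an α,β-unsaturated methyl ketone gives the cross-conjugated 2-silyloxydiene; the unhindered C13 methyl should react ahead of the C3 methylene, which lies between the ketone and the silyloxy-bearing C4.

Step 22
Reactants: 30 open-chain silyloxydiene isopropenyl ketone
Product: 31 bicyclic C11=C12 silyl enol ether with C2 ketone (ring A and the ten-membered ring closed, C15 and H10 trans)
Conditions: toluene (0.5 mM), BHT, 180 °C, sealed vessel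
Reagents that add atoms: none
Why: A thermal, concerted but asynchronous [4+2] cycloaddition of normal electron demand: the silyloxy group raises the coefficient at C13, which bonds to the enone β-carbon C14, while C10 bonds to C1. The closest known reaction type is the macrocyclising type 1 intramolecular Diels–Alder reaction that closes a cyclohexene together with an 11- to 14-membered carbocycle. Ring A closes by the cycloaddition itself, and the ten-membered ring closes in the fused mode because the eight-atom tether C2–C9 joins the dienophile carbon C1 to the diene terminus C10. C10 is set by the diene face: A(1,3) strain with the C20 methyl holds H9 in the diene plane, so C8 (the tether) and O9 lie on opposite faces and the dienophile can only arrive from the C8 face. C1 is set relative to C10 by the exo position of the C2 carbonyl with the C15 methyl endo, the usual preference of α-methyl enones, which places C15 cis to C9 and gives the trans ring fusion. The step needs fused (para) regiochemistry, exo selectivity, one diene face and cyclisation ahead of oligomerisation; the first is secured by the 2-silyloxy group together with the tether, the second and third by the α-methyl group and the C9 stereocentre, and the last by high dilution and by the turns that the Z-alkene, the spiro lactone and the acetonide put into the tether.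

Step 23
Reactants: 31 silyl enol ether
Product: 32 C2,C12-diketone with free C4–OH and 11-methyl cis to C15
Conditions: HF·pyridine, pyridine, THF, 0 °C → rt
Reagents that add atoms: none
Why: Protodesilylation of the silyl enol ether; carbon protonation at C11 should occur on the face opposite C9 (on C10) and C15 (on C1), giving the kinetic epimer needed, and the same reagent frees C4–OH while the acetonide stays.

Step 24
Reactants: 32 β-hydroxy ketone
Product: 33 C4 acetate with C2–OH (1,3-anti) and C12 ketone unchanged
Conditions: SmI2 (30 mol%), MeCHO, THF, −10 °C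
Reagents that add atoms: acetaldehyde, CC=O
Why: Evans–Tishchenko reduction; the samarium-bound hemiacetal on O4 delivers hydride to C2 within a six-membered transition state, giving the 1,3-anti alcohol and leaving the acetate on O4; the C12 ketone has no β-hydroxyl and is not reduced.

Step 25
Reactants: 33 C12 ketone
Product: 35 C13=C14 enone with C4 acetate and C2–OH, via C12=C13 trimethylsilyl enol ether 34 (not isolated)
Conditions: LiN(i-Pr)2, Me3SiCl, THF, −78 °C; then Pd(OAc)2, MeCN, rt; citric acid, MeOH, 0 °C
Reagents that add atoms: none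
Why: Saegusa–Ito oxidation; kinetic deprotonation takes the C13 methylene, not the tertiary C11–H, the silyl enol ether is dehydrogenated by Pd(OAc)2, and the O2 silyl ether formed in the first stage is cleaved in the work-up (an acetyl shift from O4 to O2 would not matter, since O2 is acetylated in step 27).

Step 26
Reactants: 35 enone acetonide
Product: 36 triol enone (C2–OH, C8–OH, C9–OH) with C4 acetate
Conditions: CF3CO2H/H2O (9:1), 0 °C
Reagents that add atoms: none
Why: Acid hydrolysis of the acetonide; C4 is already an acetate, which makes ionisation of the allylic position less likely than with a free allylic alcohol.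

Step 27
Reactants: 36 triol
Product: 37 2,4,9-triacetate enone with free tertiary 8-OH
Conditions: Ac2O, pyridine, DMAP (cat.), CH2Cl2, 0 °C → rt
Reagents that add atoms: acetic anhydride, CC(=O)OC(C)=O
Why: Acetylation of the two secondary hydroxyls; the tertiary 8-OH, flanked by three substituted carbons, should not be acylated under these conditions.

Step 28
Reactants: 37 enone
Product: 39 14-hydroxy 12-ketone (hydroxyl on the face opposite C15), via C14 pinacol boronate 38 (not isolated)
Conditions: CuCl (5 mol%), DPEphos, NaOt-Bu (5 mol%), B2pin2, MeOH (2 equiv), THF, rt; then H2O2, pH 7 phosphate buffer, 0 °C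
Reagents that add atoms: hydrogen peroxide, OO
Why: Copper-catalysed conjugate borylation of the enone followed by oxidation of the C–B bond with retention; the boryl group should add to C14 from the face opposite the C15 methyl on C1, and the near-neutral conditions spare the acetates.

Step 29
Reactants: 39 β-hydroxy ketone
Product: 40 CNP0183630.2
Conditions: SmI2 (30 mol%), MeCHO, THF, −10 °C
Reagents that add atoms: acetaldehyde, CC=O
Why: Evans–Tishchenko reduction; the hemiacetal on O14 delivers hydride to C12 from its own face, giving the 1,3-anti 12-hydroxyl and leaving the acetate on O14, so the target appears with 12-OH and 8-OH free and without a selective acylation.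

## Compound list

1 | (R)-4-benzyl-3-propanoyl-1,3-oxazolidin-2-one | CCC(=O)N1[C@H](Cc2ccccc2)COC1=O | starting material
2 | (S)-2,2-dimethyl-1,3-dioxolane-4-carbaldehyde | O=C[C@@H]1COC(C)(C)O1 | starting material
3 | dibutylboron (Z)-enolate of 1 | C/C=C(\OB(CCCC)CCCC)N1[C@H](Cc2ccccc2)COC1=O | intermediate
4 | (R)-4-benzyl-3-[(2R,3R)-3-[(S)-2,2-dimethyl-1,3-dioxolan-4-yl]-3-hydroxy-2-methylpropanoyl]-1,3-oxazolidin-2-one | O=C(N1[C@H](Cc2ccccc2)COC1=O)[C@H](C)[C@@H](O)[C@@H]1COC(C)(C)O1 | intermediate
5 | (1R,2S)-1-[(S)-2,2-dimethyl-1,3-dioxolan-4-yl]-2-methylpropane-1,3-diol | OC[C@H](C)[C@@H](O)[C@@H]1COC(C)(C)O1 | intermediate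
6 | (1R,2S)-3-[tert-butyl(diphenyl)silyl]oxy-1-[(S)-2,2-dimethyl-1,3-dioxolan-4-yl]-2-methylpropan-1-ol | CC(C)(C)[Si](c1ccccc1)(c1ccccc1)OC[C@H](C)[C@@H](O)[C@@H]1COC(C)(C)O1 | intermediate
7 | (S)-3-[tert-butyl(diphenyl)silyl]oxy-1-[(S)-2,2-dimethyl-1,3-dioxolan-4-yl]-2-methylpropan-1-one | CC(C)(C)[Si](c1ccccc1)(c1ccccc1)OC[C@H](C)C(=O)[C@@H]1COC(C)(C)O1 | intermediate
8 | (2S,4S)-5-[tert-butyl(diphenyl)silyl]oxy-1,2-dihydroxy-4-methylpentan-3-one | CC(C)(C)[Si](c1ccccc1)(c1ccccc1)OC[C@H](C)C(=O)[C@@H](O)CO | intermediate
9 | (2S,4S)-5-[tert-butyl(diphenyl)silyl]oxy-2-hydroxy-4-methyl-1-(trityloxy)pentan-3-one | CC(C)(C)[Si](c1ccccc1)(c1ccccc1)OC[C@H](C)C(=O)[C@@H](O)COC(c1ccccc1)(c1ccccc1)c1ccccc1 | intermediate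
10 | (triphenylphosphoranylidene)acetate ester of 9 at O7 | CC(C)(C)[Si](c1ccccc1)(c1ccccc1)OC[C@H](C)C(=O)[C@@H](OC(=O)C=P(c1ccccc1)(c1ccccc1)c1ccccc1)COC(c1ccccc1)(c1ccccc1)c1ccccc1 | intermediate
11 | (5R)-4-[(2R)-1-[tert-butyl(diphenyl)silyl]oxypropan-2-yl]-5-(trityloxymethyl)furan-2(5H)-one | O=C1C=C([C@@H](C)CO[Si](c2ccccc2)(c2ccccc2)C(C)(C)C)[C@H](COC(c2ccccc2)(c2ccccc2)c2ccccc2)O1 | intermediate
12 | (3S,4R,5S)-4-[(2S)-1-[tert-butyl(diphenyl)silyl]oxypropan-2-yl]-3,4-dihydroxy-5-(trityloxymethyl)oxolan-2-one | O=C1[C@@H](O)[C@](O)([C@@H](C)CO[Si](c2ccccc2)(c2ccccc2)C(C)(C)C)[C@H](COC(c2ccccc2)(c2ccccc2)c2ccccc2)O1 | intermediate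
13 | 3,4-O-isopropylidene acetal of 12 (cis-fused furo[3,4-d][1,3]dioxol-4-one) | O=C1[C@H]2OC(C)(C)O[C@@]2([C@@H](C)CO[Si](c3ccccc3)(c3ccccc3)C(C)(C)C)[C@H](COC(c3ccccc3)(c3ccccc3)c3ccccc3)O1 | intermediate
14 | desilylated 13: 6a-[(2S)-1-hydroxypropan-2-yl] acetonide lactone with trityl ether | O=C1[C@H]2OC(C)(C)O[C@@]2([C@@H](C)CO)[C@H](COC(c3ccccc3)(c3ccccc3)c3ccccc3)O1 | intermediate
15 | (4S,5S)-5-[(1S)-1-hydroxy-2-(trityloxy)ethyl]-5-[(2S)-1-hydroxypropan-2-yl]-N-methoxy-N,2,2-trimethyl-1,3-dioxolane-4-carboxamide | CON(C)C(=O)[C@H]1OC(C)(C)O[C@@]1([C@@H](C)CO)[C@@H](O)COC(c2ccccc2)(c2ccccc2)c2ccccc2 | intermediate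
16 | C19 lactol: 8-hydroxy-N-methoxy-N,2,2,9-tetramethyl-6-(trityloxymethyl)-1,3,7-trioxaspiro[4.4]nonane-4-carboxamide | CON(C)C(=O)[C@H]1OC(C)(C)O[C@@]12[C@H](COC(c3ccccc3)(c3ccccc3)c3ccccc3)OC(O)[C@@H]2C | intermediate
17 | (4S,5S,6S,9R)-N-methoxy-N,2,2,9-tetramethyl-8-oxo-6-(trityloxymethyl)-1,3,7-trioxaspiro[4.4]nonane-4-carboxamide | CON(C)C(=O)[C@H]1OC(C)(C)O[C@@]12[C@H](COC(c3ccccc3)(c3ccccc3)c3ccccc3)OC(=O)[C@@H]2C | intermediate
18 | (4S,5S,6S,9R)-6-(hydroxymethyl)-N-methoxy-N,2,2,9-tetramethyl-8-oxo-1,3,7-trioxaspiro[4.4]nonane-4-carboxamide | CON(C)C(=O)[C@H]1OC(C)(C)O[C@@]12[C@H](CO)OC(=O)[C@@H]2C | intermediate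
19 | (4S,5S,6R,9R)-6-formyl-N-methoxy-N,2,2,9-tetramethyl-8-oxo-1,3,7-trioxaspiro[4.4]nonane-4-carboxamide | CON(C)C(=O)[C@H]1OC(C)(C)O[C@@]12[C@H](C=O)OC(=O)[C@@H]2C | intermediate
20 | ethyl 2-[bis(2,2,2-trifluoroethoxy)phosphoryl]propanoate | CCOC(=O)C(C)P(=O)(OCC(F)(F)F)OCC(F)(F)F | starting material
21 | ethyl (Z)-3-[(4S,5S,6S,9R)-4-[methoxy(methyl)carbamoyl]-2,2,9-trimethyl-8-oxo-1,3,7-trioxaspiro[4.4]nonan-6-yl]-2-methylprop-2-enoate | CON(C)C(=O)[C@H]1OC(C)(C)O[C@@]12[C@H](/C=C(/C)C(=O)OCC)OC(=O)[C@@H]2C | intermediate
22 | (4S,5S,6S,9R)-8-hydroxy-6-[(Z)-3-hydroxy-2-methylprop-1-enyl]-2,2,9-trimethyl-1,3,7-trioxaspiro[4.4]nonane-4-carbaldehyde (lactol epimers) | O=C[C@H]1OC(C)(C)O[C@@]12[C@H](/C=C(/C)CO)OC(O)[C@@H]2C | intermediate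
23 | 3-(triphenylphosphoranylidene)butan-2-one | CC(=O)C(C)=P(c1ccccc1)(c1ccccc1)c1ccccc1 | starting material
24 | (E)-4-[(4R,5S,6S,9R)-8-hydroxy-6-[(Z)-3-hydroxy-2-methylprop-1-enyl]-2,2,9-trimethyl-1,3,7-trioxaspiro[4.4]nonan-4-yl]-3-methylbut-3-en-2-one (lactol epimers) | CC(=O)/C(C)=C/[C@H]1OC(C)(C)O[C@@]12[C@H](/C=C(/C)CO)OC(O)[C@@H]2C | intermediate
25 | (Z)-2-methyl-3-[2,2,9-trimethyl-4-[(E)-2-methyl-3-oxobut-1-enyl]-8-oxo-1,3,7-trioxaspiro[4.4]nonan-6-yl]prop-2-enal (C7, C8, C9, C17 as in 40) | CC(=O)/C(C)=C/[C@H]1OC(C)(C)O[C@@]12[C@H](/C=C(/C)C=O)OC(=O)[C@@H]2C | intermediate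
26 | 3-methylbut-3-en-2-one | CC(=O)C(C)=C | starting material
27 | diisopinocampheylboron enolate of 26, Ipc groups from (+)-α-pinene | C=C(OB([C@@H]1C[C@@H]2C[C@H]([C@H]1C)C2(C)C)[C@@H]1C[C@@H]2C[C@H]([C@H]1C)C2(C)C)C(C)=C | intermediate
28 | 6-[(1Z,3R)-3-hydroxy-2,6-dimethyl-5-oxohepta-1,6-dienyl]-2,2,9-trimethyl-4-[(E)-2-methyl-3-oxobut-1-enyl]-1,3,7-trioxaspiro[4.4]nonan-8-one (C7, C8, C9, C17 as in 40) | CC(=O)/C(C)=C/[C@H]1OC(C)(C)O[C@@]12[C@H](/C=C(/C)[C@H](O)CC(=O)C(C)=C)OC(=O)[C@@H]2C | intermediate
29 | C4 tert-butyldimethylsilyl ether of 28 | CC(=O)/C(C)=C/[C@H]1OC(C)(C)O[C@@]12[C@H](/C=C(/C)[C@H](O[Si](C)(C)C(C)(C)C)CC(=O)C(C)=C)OC(=O)[C@@H]2C | intermediate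
30 | open-chain silyloxydiene isopropenyl ketone (cyclisation precursor) | C=C(O[Si](C)(C)C(C)(C)C)/C(C)=C/[C@H]1OC(C)(C)O[C@@]12[C@H](/C=C(/C)[C@H](O[Si](C)(C)C(C)(C)C)CC(=O)C(C)=C)OC(=O)[C@@H]2C | intermediate
31 | bicyclic C11=C12 silyl enol ether with C2 ketone, C4 silyl ether, O8/O9 acetonide (C1 and C10 as in 40) | C1CC(O[Si](C)(C)C(C)(C)C)=C(C)[C@@H]2[C@H]3OC(C)(C)O[C@@]34[C@H](/C=C(/C)[C@H](O[Si](C)(C)C(C)(C)C)CC(=O)[C@]21C)OC(=O)[C@@H]4C | intermediate
32 | C2,C12-diketone with C4–OH, O8/O9 acetonide, 11-methyl cis to C15 | C1CC(=O)[C@H](C)[C@@H]2[C@H]3OC(C)(C)O[C@@]34[C@H](/C=C(/C)[C@H](O)CC(=O)[C@]21C)OC(=O)[C@@H]4C | intermediate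
33 | C4 acetate, C2 alcohol (1,3-anti), C12 ketone, O8/O9 acetonide | C1CC(=O)[C@H](C)[C@@H]2[C@H]3OC(C)(C)O[C@@]34[C@H](/C=C(/C)[C@H](OC(C)=O)C[C@@H](O)[C@]21C)OC(=O)[C@@H]4C | intermediate
34 | C12=C13 trimethylsilyl enol ether and O2 trimethylsilyl ether of 33 | C1C=C(O[Si](C)(C)C)[C@H](C)[C@@H]2[C@H]3OC(C)(C)O[C@@]34[C@H](/C=C(/C)[C@H](OC(C)=O)C[C@@H](O[Si](C)(C)C)[C@]21C)OC(=O)[C@@H]4C | intermediate
35 | C13=C14 enone with C4 acetate, C2–OH, O8/O9 acetonide | C1=CC(=O)[C@H](C)[C@@H]2[C@H]3OC(C)(C)O[C@@]34[C@H](/C=C(/C)[C@H](OC(C)=O)C[C@@H](O)[C@]21C)OC(=O)[C@@H]4C | intermediate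
36 | C13=C14 enone with C4 acetate and free 2-, 8- and 9-hydroxyls | C1=CC(=O)[C@H](C)[C@@H]2[C@@H](O)[C@@]3(O)[C@H](/C=C(/C)[C@H](OC(C)=O)C[C@@H](O)[C@]21C)OC(=O)[C@@H]3C | intermediate
37 | 2,4,9-triacetate C13=C14 enone with free 8-OH | C1=CC(=O)[C@H](C)[C@@H]2[C@@H](OC(C)=O)[C@@]3(O)[C@H](/C=C(/C)[C@H](OC(C)=O)C[C@@H](OC(C)=O)[C@]21C)OC(=O)[C@@H]3C | intermediate
38 | C14 pinacol boronate of the 12-ketone triacetate | CC1(C)OB([C@H]2CC(=O)[C@H](C)[C@@H]3[C@@H](OC(C)=O)[C@@]4(O)[C@H](/C=C(/C)[C@H](OC(C)=O)C[C@@H](OC(C)=O)[C@]32C)OC(=O)[C@@H]4C)OC1(C)C | intermediate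
39 | 14-hydroxy 12-ketone 2,4,9-triacetate | O[C@H]1CC(=O)[C@H](C)[C@@H]2[C@@H](OC(C)=O)[C@@]3(O)[C@H](/C=C(/C)[C@H](OC(C)=O)C[C@@H](OC(C)=O)[C@]21C)OC(=O)[C@@H]3C | intermediate
40 | CNP0183630.2: (1R,2R,4R,5Z,7S,8S,9R,10S,11R,12S,14S,17R)-2,4,9,14-tetraacetoxy-8,12-dihydroxy 19,7-lactone (numbering of the analysis) | CC(=O)O[C@H]1C[C@H](O)[C@H](C)[C@@H]2[C@@H](OC(C)=O)[C@@]3(O)[C@H](/C=C(/C)[C@H](OC(C)=O)C[C@@H](OC(C)=O)[C@]21C)OC(=O)[C@@H]3C | target

## Step count and least certain steps

Total step count: 29. Longest linear sequence: 29 steps (1 or 2 to 40); 20, 23 and 26 enter as single commercial inputs.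

**Step 22 (key step).** The most likely failures are oligomerisation in place of the entropically costly closure of the ten-membered ring, a thermal [1,5]-hydrogen shift of the silyloxydiene (C9–H to C13) at the temperature needed, and leakage into the endo or wrong-face transition state if the tether cannot span the exo geometry. Fallback: from 29, before the diene is made, an anionic double Michael reaction in one flask (LiN(SiMe3)2, THF, −78 → 0 °C, high dilution). The kinetic C13 enolate adds to C14, and the C1 enolate so formed closes across the ring on C10, giving the same two bonds stepwise and the C4 silyl ether diketone F1. HF·pyridine then removes the silyl ether and the route is rejoined at 32.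

**Step 21.** Enolisation may not discriminate fully between the two ketones, so that the C3 methylene of the isopropenyl ketone is also silylated and the dienophile is lost. Fallback: from 25, hold C2 as a thioester until the diene is in place. An asymmetric Mukaiyama aldol (Sn(OTf)2, chiral diamine, 1-(ethylsulfanyl)-1-(trimethylsilyloxy)ethene) gives the β-hydroxy thioester F2. Silylation gives the silyl ether F3. The silyl triflate with Et3N then enolises only the methyl ketone, giving the silyloxydiene thioester F4. A Liebeskind–Srogl coupling with isopropenylboronic acid pinacol ester (Pd2(dba)3, tri(2-furyl)phosphine, copper thiophene-2-carboxylate Cu(O2CC4H3S)) returns to the route at 30.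

**Step 19.** Facial control by the Ipc ligands is only moderate for methyl ketone enolates, and the remote stereocentres of 25 may oppose it, giving poor selectivity at C4. Fallback: from 25, a catalytic asymmetric Mukaiyama aldol through an open transition state. The trimethylsilyl dienol ether F5 (from 26 with Me3SiCl, NaI and Et3N) is added under a tartaric-acid-derived (acyloxy)borane catalyst, and mild acid work-up returns to the route at 28.

**Step 23.** Protonation at C11 must give the less stable epimer; loss of facial selectivity, or later equilibration through the C12 enol, would erode it. Fallback: set C11 again at the enone stage. From 35, LiN(SiMe3)2 (2 equiv, THF, −78 °C) forms the cross-conjugated lithium dienolate F6, which is quenched at −78 °C with acetic acid from the face opposite C9 and C15. This returns 35 with the 11-methyl cis to C15, and only near-neutral steps follow.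

**Step 24.** The chair transition state for internal hydride delivery may not be reachable inside the ten-membered ring, so that the reduction stalls or loses selectivity at the neopentyl C2 ketone. Fallback: from 31, reduce C2 with an external, reagent-controlled hydride while C12 is still masked. A Corey–Bakshi–Shibata reduction ((S)-methyl oxazaborolidine, catecholborane, toluene, −78 °C; large group C1, small group C3) gives the C2 alcohol silyl enol ether F7. HF·pyridine gives the C2,C4-diol ketone F8. Acetylation of the allylic C4 hydroxyl ahead of the neopentyl C2 hydroxyl (Ac2O, pyridine, 0 °C) returns to the route at 33.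

Further compounds

F1 | step 22 | C2,C12-diketone with C4 tert-butyldimethylsilyl ether and O8/O9 acetonide (silyl ether of 32) | C1CC(=O)[C@H](C)[C@@H]2[C@H]3OC(C)(C)O[C@@]34[C@H](/C=C(/C)[C@H](O[Si](C)(C)C(C)(C)C)CC(=O)[C@]21C)OC(=O)[C@@H]4C
F2 | step 21 | S-ethyl (3R,4Z)-3-hydroxy-4-methyl-5-(spiro lactone acetonide enone)pent-4-enethioate | CC(=O)/C(C)=C/[C@H]1OC(C)(C)O[C@@]12[C@H](/C=C(/C)[C@H](O)CC(=O)SCC)OC(=O)[C@@H]2C
F3 | step 21 | tert-butyldimethylsilyl ether of F2 | CC(=O)/C(C)=C/[C@H]1OC(C)(C)O[C@@]12[C@H](/C=C(/C)[C@H](O[Si](C)(C)C(C)(C)C)CC(=O)SCC)OC(=O)[C@@H]2C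
F4 | step 21 | silyloxydiene thioester (2-silyloxydiene of F3) | C=C(O[Si](C)(C)C(C)(C)C)/C(C)=C/[C@H]1OC(C)(C)O[C@@]12[C@H](/C=C(/C)[C@H](O[Si](C)(C)C(C)(C)C)CC(=O)SCC)OC(=O)[C@@H]2C
F5 | step 19 | 3-methyl-2-(trimethylsilyloxy)buta-1,3-diene | C=C(O[Si](C)(C)C)C(C)=C
F6 | step 23 | dilithium salt of 35: C11=C12 dienolate and C2 alkoxide | C1=CC(O[Li])=C(C)[C@@H]2[C@H]3OC(C)(C)O[C@@]34[C@H](/C=C(/C)[C@H](OC(C)=O)C[C@@H](O[Li])[C@]21C)OC(=O)[C@@H]4C
F7 | step 24 | C2 alcohol of 31 with C11=C12 silyl enol ether and C4 silyl ether retained | C1CC(O[Si](C)(C)C(C)(C)C)=C(C)[C@@H]2[C@H]3OC(C)(C)O[C@@]34[C@H](/C=C(/C)[C@H](O[Si](C)(C)C(C)(C)C)C[C@@H](O)[C@]21C)OC(=O)[C@@H]4C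
F8 | step 24 | C2,C4-diol C12 ketone with O8/O9 acetonide | C1CC(=O)[C@H](C)[C@@H]2[C@H]3OC(C)(C)O[C@@]34[C@H](/C=C(/C)[C@H](O)C[C@@H](O)[C@]21C)OC(=O)[C@@H]4C
A1 | alternative 1 | ten-membered furan-fused cycloalkynol | C1=C[C@H](O[Si](CC)(CC)CC)[C@H](C)[C@@H]2[C@@H](O[Si](C)(C)C(C)(C)C)c3c(/C=C(/C)C#C[C@@H](O)[C@]21C)oc([Si](C)(C)C)c3C
A2 | alternative 2 | O12-silyl ether of the target | CC(=O)O[C@H]1C[C@H](O[Si](C)(C)C(C)(C)C)[C@H](C)[C@@H]2[C@@H](OC(C)=O)[C@@]3(O)[C@H](/C=C(/C)[C@H](OC(C)=O)C[C@@H](OC(C)=O)[C@]21C)OC(=O)[C@@H]3C
A3 | alternative 3 | ten-membered C2 silyl enol ether with E C6=C7 | COCO[C@H]1C[C@H](O[Si](C(C)C)(C(C)C)C(C)C)[C@H](C)[C@@H]2[C@H]3OC(C)(C)O[C@@]3([C@@H](C)CO[Si](C)(C)C(C)(C)C)/C=C/[C@H](C)C/C=C(\O[Si](C)(C)C)[C@]21C
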